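The route rests on cutting the aryl ketone bond C4–C4a in ring C of the flavanone half. In ring A of that half, O1 sits on C8a, para to C6, the carbon bonded to flavone C3. The ring-opened precursor is therefore a 2-substituted phloroglucinol with a local twofold axis through C6 and C8a, so C4a and C8 are equivalent. In one operation, acid unmasks a tert-butyl ester and an intramolecular Friedel–Crafts acylation closes ring C. This fixes the 3,6-linkage without 6/8 ambiguity and leaves the (R)-benzylic ether at C2 untouched. The precursor is an (R)-3-aryloxy-3-arylpropanoate, made by Mitsunobu inversion, whose 4-oxyphenyl ring is deactivated as a benzyl carbonate.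

Key step: step 10

Assumption: the target SMILES carries no descriptor for the axis between flavone C3 and flavanone C6. Only C2 is therefore controlled, and rotamers about this bond are treated as one compound. Compounds 1, 5, 11 and 13 are taken as commercial.

Step 1
Reactants: 1 5-hydroxy-7-methoxy-2-(4-methoxyphenyl)-4H-chromen-4-one (apigenin 7,4'-dimethyl ether)
Product: 2 5-(benzyloxy)-7-methoxy-2-(4-methoxyphenyl)-4H-chromen-4-one
Conditions: BnBr, K2CO3, DMF, 80 °C
Reagents that add atoms: benzyl bromide, BrCc1ccccc1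
Why: Williamson etherification; the chelated 5-OH is the only acidic site, so heating with base and benzyl bromide should alkylate it and remove the proton that the later organometallic steps could not tolerate.

Step 2
Reactants: 2 5-(benzyloxy)-7-methoxy-2-(4-methoxyphenyl)-4H-chromen-4-one
Product: 4 5-(benzyloxy)-3-iodo-7-methoxy-2-(4-methoxyphenyl)-4H-chromen-4-one, via 3-lithioflavone 3 (not isolated)
Conditions: LDA, THF, −78 °C; then I2, −78 °C to rt
Reagents that add atoms: iodine, II
Why: Lithiation of flavones at C3, the vinylic position next to the coordinating C4 carbonyl, followed by an iodine quench is a known entry to 3-iodoflavones, and LDA is too weak a base to metalate the alkoxyarene rings.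

Step 3
Reactants: 5 3,5-bis(benzyloxy)phenol
Product: 6 [3,5-bis(benzyloxy)phenoxy]triisopropylsilane
Conditions: TIPSCl, imidazole, DMF, rt
Reagents that add atoms: triisopropylsilyl chloride, CC(C)[Si](Cl)(C(C)C)C(C)C
Why: Standard phenol silylation; the bulky, poorly coordinating silyl ether shields its two neighbouring positions in the next metalation and marks the oxygen that becomes O1.

Step 4
Reactants: 6 [3,5-bis(benzyloxy)phenoxy]triisopropylsilane; 4 5-(benzyloxy)-3-iodo-7-methoxy-2-(4-methoxyphenyl)-4H-chromen-4-one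
Product: 9 5-(benzyloxy)-3-[2,6-bis(benzyloxy)-4-(triisopropylsilyloxy)phenyl]-7-methoxy-2-(4-methoxyphenyl)-4H-chromen-4-one, via aryllithium 7 (not isolated), via arylzinc chloride 8 (not isolated)
Conditions: n-BuLi, THF, 0 °C; ZnCl2, 0 °C to rt; then 4, Pd2(dba)3, RuPhos, THF, 65 °C
Reagents that add atoms: none
Why: Directed ortho-metalation should occur at the carbon flanked by the two coordinating benzyloxy groups (para to the shielded silyloxy group), and after transmetalation to zinc a Negishi coupling with a bulky dialkylbiarylphosphine, a system known for biaryls with four ortho substituents, joins it to the C3–I bond, into which zerovalent palladium inserts readily.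

Step 5
Reactants: 9 5-(benzyloxy)-3-[2,6-bis(benzyloxy)-4-(triisopropylsilyloxy)phenyl]-7-methoxy-2-(4-methoxyphenyl)-4H-chromen-4-one
Product: 10 5-(benzyloxy)-3-[2,6-bis(benzyloxy)-4-hydroxyphenyl]-7-methoxy-2-(4-methoxyphenyl)-4H-chromen-4-one
Conditions: TBAF, THF, 0 °C; aqueous work-up
Reagents that add atoms: none
Why: Fluoride-induced cleavage of the aryl silyl ether, driven by the Si–F bond, frees only the phenol para to the biaryl bond and leaves the benzyl ethers and the flavone untouched.

Step 6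
Reactants: 11 4-hydroxybenzaldehyde
Product: 12 benzyl 4-formylphenyl carbonate
Conditions: CbzCl, Et3N, CH2Cl2, 0 °C
Reagents that add atoms: benzyl chloroformate, O=C(Cl)OCc1ccccc1
Why: Acylation of the phenol with a chloroformate turns the donor oxygen into a weakly withdrawing group that later suppresses benzylic ionisation and can be removed by hydrogenolysis.

Step 7
Reactants: 12 benzyl 4-formylphenyl carbonate; 13 tert-butyl diazoacetate
Product: 14 tert-butyl 3-{4-[(benzyloxycarbonyl)oxy]phenyl}-3-oxopropanoate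
Conditions: NbCl5 (cat.), CH2Cl2, rt
Reagents that add atoms: none
Why: Roskamp homologation; Lewis-acid-promoted addition of the diazoacetate to the aldehyde, 1,2-hydride shift and loss of N2 give the β-keto ester under conditions that spare the carbonate.

Step 8
Reactants: 14 tert-butyl 3-{4-[(benzyloxycarbonyl)oxy]phenyl}-3-oxopropanoate
Product: 15 tert-butyl (S)-3-{4-[(benzyloxycarbonyl)oxy]phenyl}-3-hydroxypropanoate
Conditions: RuCl[(S,S)-TsDPEN](p-cymene) (cat.), HCO2H/Et3N 5:2, CH2Cl2, rt
Reagents that add atoms: none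
Why: Noyori-type asymmetric transfer hydrogenation of an aryl ketone; the (S,S)-catalyst delivers hydride to the Re face through the CH–π-organised six-membered transition state known for aryl ketones and aroylacetates, which sets the (S)-carbinol.

Step 9
Reactants: 10 5-(benzyloxy)-3-[2,6-bis(benzyloxy)-4-hydroxyphenyl]-7-methoxy-2-(4-methoxyphenyl)-4H-chromen-4-one; 15 tert-butyl (S)-3-{4-[(benzyloxycarbonyl)oxy]phenyl}-3-hydroxypropanoate
Product: 16 tert-butyl (R)-3-{3,5-bis(benzyloxy)-4-[5-(benzyloxy)-7-methoxy-2-(4-methoxyphenyl)-4-oxo-4H-chromen-3-yl]phenoxy}-3-{4-[(benzyloxycarbonyl)oxy]phenyl}propanoate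
Conditions: PPh3, DIAD, toluene, 0 °C to rt
Reagents that add atoms: none
Why: Mitsunobu etherification; the unhindered phenol of 10 displaces the oxyphosphonium group in an SN2 process with inversion, (S) to (R), and the withdrawing carbonate disfavours an ionising pathway that would erode the configuration.

Step 10
Reactants: 16 tert-butyl (R)-3-{3,5-bis(benzyloxy)-4-[5-(benzyloxy)-7-methoxy-2-(4-methoxyphenyl)-4-oxo-4H-chromen-3-yl]phenoxy}-3-{4-[(benzyloxycarbonyl)oxy]phenyl}propanoate
Product: 19 benzyl 4-{(2R)-5,7-bis(benzyloxy)-6-[5-(benzyloxy)-7-methoxy-2-(4-methoxyphenyl)-4-oxo-4H-chromen-3-yl]-4-oxochroman-2-yl}phenyl carbonate, via carboxylic acid 17 (not isolated), via acyl trifluoroacetate 18 (not isolated)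
Conditions: TFA, CH2Cl2, 0 °C to rt; evaporate; TFAA, CH2Cl2, 0 °C
Reagents that add atoms: none
Why: TFA removes the tert-butyl group as 2-methylpropene to give acid 17, TFAA converts it into the acyl trifluoroacetate 18, and the trialkoxy-substituted ring attacks the activated carbonyl through C4a, after which proton loss restores aromaticity and gives the aryl ketone. The reaction type is the intramolecular Friedel–Crafts acylation of 3-aryloxypropanoic acids to chroman-4-ones under mixed-anhydride activation. Ring C closes in a 6-(enolendo)-exo-trig mode, with the C4a=C8a bond of the arene inside the new six-membered ring and the C=O bond outside it. No stereocentre is formed; C2 is carried through unchanged because none of its bonds takes part, and ionisation of the benzylic C2–O1 bond is held back by the withdrawing carbonate on the aryl ring and by the β-acyl group. Site selectivity is secured by the substrate, because the two positions ortho to O1 are exchanged by the local twofold axis through C6 and C8a, so both give the same 6-linked constitution and an 8-linked isomer cannot arise. Chemoselectivity follows from the six-membered transition state and from the deactivation of flavone ring A and the anisyl ring by conjugation with the pyranone carbonyl.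

Step 11
Reactants: 19 benzyl 4-{(2R)-5,7-bis(benzyloxy)-6-[5-(benzyloxy)-7-methoxy-2-(4-methoxyphenyl)-4-oxo-4H-chromen-3-yl]-4-oxochroman-2-yl}phenyl carbonate
Product: 20 (2R)-5,7-dihydroxy-6-[5-hydroxy-7-methoxy-2-(4-methoxyphenyl)-4-oxo-4H-chromen-3-yl]-2-(4-hydroxyphenyl)chroman-4-one (target)
Conditions: H2 (1 atm), Pd/C, EtOAc/MeOH, rt
Reagents that add atoms: none
Why: Catalytic hydrogenolysis cleaves the three benzyl ethers and the benzyl carbonate (which then loses CO2) under neutral conditions, so the base-sensitive C2 stereocentre is not epimerised and the methyl ethers and the tetrasubstituted flavone double bond stay untouched.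

Compound list
1 | 5-hydroxy-7-methoxy-2-(4-methoxyphenyl)-4H-chromen-4-one | COc1ccc(-c2cc(=O)c3c(O)cc(OC)cc3o2)cc1 | starting material
2 | 5-(benzyloxy)-7-methoxy-2-(4-methoxyphenyl)-4H-chromen-4-one | COc1ccc(-c2cc(=O)c3c(OCc4ccccc4)cc(OC)cc3o2)cc1 | intermediate
3 | 3-lithio-5-(benzyloxy)-7-methoxy-2-(4-methoxyphenyl)-4H-chromen-4-one | [Li]c1c(-c2ccc(OC)cc2)oc2cc(OC)cc(OCc3ccccc3)c2c1=O | intermediate
4 | 5-(benzyloxy)-3-iodo-7-methoxy-2-(4-methoxyphenyl)-4H-chromen-4-one | COc1ccc(-c2oc3cc(OC)cc(OCc4ccccc4)c3c(=O)c2I)cc1 | intermediate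
5 | 3,5-bis(benzyloxy)phenol | Oc1cc(OCc2ccccc2)cc(OCc2ccccc2)c1 | starting material
6 | [3,5-bis(benzyloxy)phenoxy]triisopropylsilane | CC(C)[Si](Oc1cc(OCc2ccccc2)cc(OCc2ccccc2)c1)(C(C)C)C(C)C | intermediate
7 | 2,6-bis(benzyloxy)-4-(triisopropylsilyloxy)phenyllithium | [Li]c1c(OCc2ccccc2)cc(O[Si](C(C)C)(C(C)C)C(C)C)cc1OCc1ccccc1 | intermediate
8 | 2,6-bis(benzyloxy)-4-(triisopropylsilyloxy)phenylzinc chloride | Cl[Zn]c1c(OCc2ccccc2)cc(O[Si](C(C)C)(C(C)C)C(C)C)cc1OCc1ccccc1 | intermediate
9 | 5-(benzyloxy)-3-[2,6-bis(benzyloxy)-4-(triisopropylsilyloxy)phenyl]-7-methoxy-2-(4-methoxyphenyl)-4H-chromen-4-one | COc1ccc(-c2oc3cc(OC)cc(OCc4ccccc4)c3c(=O)c2-c2c(OCc3ccccc3)cc(O[Si](C(C)C)(C(C)C)C(C)C)cc2OCc2ccccc2)cc1 | intermediate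
10 | 5-(benzyloxy)-3-[2,6-bis(benzyloxy)-4-hydroxyphenyl]-7-methoxy-2-(4-methoxyphenyl)-4H-chromen-4-one | COc1ccc(-c2oc3cc(OC)cc(OCc4ccccc4)c3c(=O)c2-c2c(OCc3ccccc3)cc(O)cc2OCc2ccccc2)cc1 | intermediate
11 | 4-hydroxybenzaldehyde | O=Cc1ccc(O)cc1 | starting material
12 | benzyl 4-formylphenyl carbonate | O=Cc1ccc(OC(=O)OCc2ccccc2)cc1 | intermediate
13 | tert-butyl diazoacetate | CC(C)(C)OC(=O)C=[N+]=[N-] | starting material
14 | tert-butyl 3-{4-[(benzyloxycarbonyl)oxy]phenyl}-3-oxopropanoate | CC(C)(C)OC(=O)CC(=O)c1ccc(OC(=O)OCc2ccccc2)cc1 | intermediate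
15 | tert-butyl (S)-3-{4-[(benzyloxycarbonyl)oxy]phenyl}-3-hydroxypropanoate | CC(C)(C)OC(=O)C[C@H](O)c1ccc(OC(=O)OCc2ccccc2)cc1 | intermediate
16 | tert-butyl (R)-3-{3,5-bis(benzyloxy)-4-[5-(benzyloxy)-7-methoxy-2-(4-methoxyphenyl)-4-oxo-4H-chromen-3-yl]phenoxy}-3-{4-[(benzyloxycarbonyl)oxy]phenyl}propanoate | COc1ccc(-c2oc3cc(OC)cc(OCc4ccccc4)c3c(=O)c2-c2c(OCc3ccccc3)cc(O[C@H](CC(=O)OC(C)(C)C)c3ccc(OC(=O)OCc4ccccc4)cc3)cc2OCc2ccccc2)cc1 | intermediate
17 | (R)-3-{3,5-bis(benzyloxy)-4-[5-(benzyloxy)-7-methoxy-2-(4-methoxyphenyl)-4-oxo-4H-chromen-3-yl]phenoxy}-3-{4-[(benzyloxycarbonyl)oxy]phenyl}propanoic acid | COc1ccc(-c2oc3cc(OC)cc(OCc4ccccc4)c3c(=O)c2-c2c(OCc3ccccc3)cc(O[C@H](CC(=O)O)c3ccc(OC(=O)OCc4ccccc4)cc3)cc2OCc2ccccc2)cc1 | intermediate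
18 | mixed anhydride of acid 17 with trifluoroacetic acid, (R) | COc1ccc(-c2oc3cc(OC)cc(OCc4ccccc4)c3c(=O)c2-c2c(OCc3ccccc3)cc(O[C@H](CC(=O)OC(=O)C(F)(F)F)c3ccc(OC(=O)OCc4ccccc4)cc3)cc2OCc2ccccc2)cc1 | intermediate
19 | benzyl 4-{(2R)-5,7-bis(benzyloxy)-6-[5-(benzyloxy)-7-methoxy-2-(4-methoxyphenyl)-4-oxo-4H-chromen-3-yl]-4-oxochroman-2-yl}phenyl carbonate | COc1ccc(-c2oc3cc(OC)cc(OCc4ccccc4)c3c(=O)c2-c2c(OCc3ccccc3)cc3c(c2OCc2ccccc2)C(=O)C[C@H](c2ccc(OC(=O)OCc4ccccc4)cc2)O3)cc1 | intermediate
20 | (2R)-5,7-dihydroxy-6-[5-hydroxy-7-methoxy-2-(4-methoxyphenyl)-4-oxo-4H-chromen-3-yl]-2-(4-hydroxyphenyl)chroman-4-one | COc1ccc(-c2oc3cc(OC)cc(O)c3c(=O)c2-c2c(O)cc3c(c2O)C(=O)C[C@H](c2ccc(O)cc2)O3)cc1 | target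

Total step count: 11.
Longest linear sequence: 7 steps (steps 1, 2, 4, 5, 9, 10 and 11, starting from 1).

Steps most likely to fail

**Step 10 (key step).**
- Risk: the benzylic C2–O1 bond may ionise, or acid may induce β-elimination of the phenol, before the ring closes. Either process erodes the configuration at C2. The electron-rich ring may also capture the tert-butyl cation.
- Fallback (sets out from 10, comes back at 20): the stereocentre is taken out of the acid step.
 - Phenol 10 is added to tert-butyl propiolate (DABCO, CH2Cl2) to give the tert-butyl (E)-3-aryloxyacrylate F1.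
 - TFA and then TFAA close the same C4–C4a bond to the 2-unsubstituted chromone F2. Warming is allowed here, because nothing can racemise and the protonated enol ether equilibrates its E and Z forms.
 - A Pd(OCOCF3)2/t-BuPyOx-catalysed asymmetric conjugate addition of 4-(benzyloxy)phenylboronic acid follows, using the ligand enantiomer that attacks the face leading to (2R). It should give the tetrabenzyl flavanone F3, since the tetrasubstituted flavone enone is inert.
 - Hydrogenolysis as in step 11 gives 20.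

**Step 9.**
- Risk: β-elimination of the activated alcohol to the cinnamate, driven by the acidified hydrogens next to the ester, and partial loss of inversion.
- Fallback (sets out from 12 and 10, comes back at 17): the ester is replaced by a masked acid that carries no acidified hydrogens.
 - Keck allylation of 12 (allyltributylstannane, Ti(OiPr)4/BINOL, Si-face attack) gives the (S)-homoallylic alcohol F4.
 - Mitsunobu reaction with 10 gives the (R)-homoallyl aryl ether F5.
 - Lemieux–Johnson cleavage (OsO4 cat., NaIO4) of the only unhindered alkene gives the (R)-3-aryloxy aldehyde F6.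
 - Pinnick oxidation (NaClO2, NaH2PO4, 2-methyl-2-butene) gives acid 17, which enters the TFAA stage of step 10.

**Step 4.**
- Risk: competing deprotonation at the benzylic CH2 groups followed by Wittig rearrangement, and slow reductive elimination in forming a biaryl bond with four flanking substituents.
- Fallback (sets out from 5 and 3, comes back at 10): no deprotonation of the central ring and no cross-coupling.
 - Teuber oxidation of 5 with (KSO3)2NO gives 2,6-bis(benzyloxy)-1,4-benzoquinone F7.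
 - The 3-lithioflavone 3 from step 2 adds to the C1 carbonyl. This is the more electrophilic one, because the C4 carbonyl is a doubly vinylogous carbonate. The product is the p-quinol F8.
 - Reductive aromatisation (Zn, AcOH) removes the tertiary hydroxyl and gives 10.

Further compounds
F1 | step 10 | tert-butyl (E)-3-{3,5-bis(benzyloxy)-4-[5-(benzyloxy)-7-methoxy-2-(4-methoxyphenyl)-4-oxo-4H-chromen-3-yl]phenoxy}acrylate | COc1ccc(-c2oc3cc(OC)cc(OCc4ccccc4)c3c(=O)c2-c2c(OCc3ccccc3)cc(O/C=C/C(=O)OC(C)(C)C)cc2OCc2ccccc2)cc1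
F2 | step 10 | 5,7-bis(benzyloxy)-6-[5-(benzyloxy)-7-methoxy-2-(4-methoxyphenyl)-4-oxo-4H-chromen-3-yl]-4H-chromen-4-one | COc1ccc(-c2oc3cc(OC)cc(OCc4ccccc4)c3c(=O)c2-c2c(OCc3ccccc3)cc3occc(=O)c3c2OCc2ccccc2)cc1
F3 | step 10 | (2R)-5,7-bis(benzyloxy)-6-[5-(benzyloxy)-7-methoxy-2-(4-methoxyphenyl)-4-oxo-4H-chromen-3-yl]-2-[4-(benzyloxy)phenyl]chroman-4-one | COc1ccc(-c2oc3cc(OC)cc(OCc4ccccc4)c3c(=O)c2-c2c(OCc3ccccc3)cc3c(c2OCc2ccccc2)C(=O)C[C@H](c2ccc(OCc4ccccc4)cc2)O3)cc1
F4 | step 9 | benzyl 4-[(S)-1-hydroxybut-3-en-1-yl]phenyl carbonate | O[C@@H](CC=C)c1ccc(OC(=O)OCc2ccccc2)cc1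
F5 | step 9 | benzyl 4-[(R)-1-{3,5-bis(benzyloxy)-4-[5-(benzyloxy)-7-methoxy-2-(4-methoxyphenyl)-4-oxo-4H-chromen-3-yl]phenoxy}but-3-en-1-yl]phenyl carbonate | COc1ccc(-c2oc3cc(OC)cc(OCc4ccccc4)c3c(=O)c2-c2c(OCc3ccccc3)cc(O[C@H](CC=C)c3ccc(OC(=O)OCc4ccccc4)cc3)cc2OCc2ccccc2)cc1
F6 | step 9 | benzyl 4-[(R)-1-{3,5-bis(benzyloxy)-4-[5-(benzyloxy)-7-methoxy-2-(4-methoxyphenyl)-4-oxo-4H-chromen-3-yl]phenoxy}-3-oxopropyl]phenyl carbonate | COc1ccc(-c2oc3cc(OC)cc(OCc4ccccc4)c3c(=O)c2-c2c(OCc3ccccc3)cc(O[C@H](CC=O)c3ccc(OC(=O)OCc4ccccc4)cc3)cc2OCc2ccccc2)cc1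
F7 | step 4 | 2,6-bis(benzyloxy)cyclohexa-2,5-diene-1,4-dione | O=C1C=C(OCc2ccccc2)C(=O)C(OCc2ccccc2)=C1
F8 | step 4 | 5-(benzyloxy)-3-[2,6-bis(benzyloxy)-1-hydroxy-4-oxocyclohexa-2,5-dien-1-yl]-7-methoxy-2-(4-methoxyphenyl)-4H-chromen-4-one | COc1ccc(-c2oc3cc(OC)cc(OCc4ccccc4)c3c(=O)c2C2(O)C(OCc3ccccc3)=CC(=O)C=C2OCc2ccccc2)cc1
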